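**Retrosynthetic overview**
1. The 1,3-diketone is cut at its CH2–C(=O)Ph bond: the last step is C-benzoylation of the methyl ketone of the 6-acetyl-5-hydroxy-7-methoxy-2,2-dimethylchromene with benzoyl chloride.
2. The 2H-pyran ring (O1, C2, C3, C4, C4a, C8a) is not closed as such. It comes from the five-membered ring (O1, C2, C3, C3a, C7a) of the isomeric 2-isopropenyl-2,3-dihydrobenzofuran by a redox-neutral one-atom ring expansion under Pd(0)/acid; the exocyclic isopropenyl carbon enters the ring between the oxygen and the old C2 and becomes C(CH3)2.
3. Enabling feature: in that dihydrobenzofuran the ring bond O1–C2 is an allylic aryl ether bond (C2 carries the isopropenyl group), its oxygen is para to the C5 acetyl group, and the adjacent benzylic ring CH2 (C3) supplies the hydrogen that migrates; the C4–OH is held in a hydrogen bond to the acetyl oxygen.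
4. The dihydrobenzofuran comes from isoprene and the 3-iodo derivative of commercial 2,4-dihydroxy-6-methoxyacetophenone by Larock heteroannulation.
5. Ring order: benzene ring bought; dihydrofuran ring (step 2); pyran ring by expansion of the dihydrofuran ring (step 3).

Key step: step 3

Remark: the target has no stereogenic centre or axis, so it is one achiral compound; the dihydrobenzofuran intermediate is therefore used as the racemate, since its only stereocentre is erased in the ring expansion.

**Step 1**
Reactants: 1 1-(2,4-dihydroxy-6-methoxyphenyl)ethan-1-one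
Product: 2 1-(2,4-dihydroxy-3-iodo-6-methoxyphenyl)ethan-1-one
Conditions: I2 (1.05 equiv), NaHCO3 (1.2 equiv), THF–H2O 1:1, 0 °C to rt
Reagents that add atoms: iodine, II
Why: Electrophilic iodination of the phenoxide of this resorcinol-type ring is expected at C3, the carbon between the two hydroxyls (the site that iodine with hydrogencarbonate attacks in resorcinol itself) and less hindered than C5 next to the methoxyl, while the mild base leaves the methyl ketone untouched; no stereocentre is formed.

**Step 2**
Reactants: 2 1-(2,4-dihydroxy-3-iodo-6-methoxyphenyl)ethan-1-one; 3 isoprene (2-methylbuta-1,3-diene)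
Product: 4 rac-1-[4-hydroxy-6-methoxy-2-(prop-1-en-2-yl)-2,3-dihydro-1-benzofuran-5-yl]ethan-1-one
Conditions: Pd(OAc)2 (5 mol %), NaHCO3 (2.5 equiv), n-Bu4NCl (1 equiv), isoprene (5 equiv), DMF, 80 °C, sealed tube
Reagents that add atoms: isoprene (3), C=CC(C)=C
Why: Larock heteroannulation of a 1,3-diene: oxidative addition into the C–I bond, transfer of the aryl group to the unsubstituted vinyl terminus of isoprene and 5-exo capture of the resulting η3-(2-methylallyl)palladium at its internal carbon by the free (non-chelated, more acidic) C4 phenoxide should give the 2-isopropenyl-dihydrobenzofuran; the new C2 stereocentre forms as a racemate, which suffices because step 3 erases it.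

**Step 3**
Reactants: 4 rac-1-[4-hydroxy-6-methoxy-2-(prop-1-en-2-yl)-2,3-dihydro-1-benzofuran-5-yl]ethan-1-one
Product: 6 1-(5-hydroxy-7-methoxy-2,2-dimethyl-2H-chromen-6-yl)ethan-1-one, via dienylphenol 5 (not isolated)
Conditions: Pd(PPh3)4 (5 mol %), PhCO2H (20 mol %), 1,4-dioxane, 100 °C, Ar
Reagents that add atoms: none
Why: Proposed new method: Pd(0) should ionise the allylic aryl ether bond O1–C2 of 4 (the leaving phenoxide is para to the acetyl group, a vinylogous carboxylate), the η3-(2-methylallyl)palladium should lose the benzylic hydrogen of the old C3 (β-hydride elimination or benzoate-assisted deprotonation) to give (E)-dienylphenol 5 and a palladium hydride, and this hydride should add back to the terminal CH2 of the diene to give the η3-1-aryl-3,3-dimethylallyl complex. After syn–anti isomerisation through the η1-benzylic form the liberated phenoxide should attack the C(CH3)2 terminus of this allyl unit, a 6-endo allylic etherification that closes the 2H-pyran ring (attack at the benzylic terminus would need a four-membered ring), so that the oxygen has moved from the old C2 to the former exocyclic carbon and the double bond has moved into the ring. The closest known reaction types are the Tsuji–Trost ionisation of allyl aryl ethers, the palladium-catalysed 1,4-elimination of allylic ethers and esters to 1,3-dienes, the Pd(0)/carboxylic acid hydroalkoxylation of 1,3-dienes by phenols and the palladium-catalysed ring expansion of 2-vinyl-substituted saturated heterocycles by 1,3-shift; new is their combination into an isomerising ring expansion of a 2-isopropenyl-2,3-dihydrobenzofuran. No stereocentre is formed and the C2 stereocentre of 4 is destroyed. The step needs ring-size selectivity (six over five or seven) and the right ring oxygen: all allylic ether isomers including 6 can re-ionise and so equilibrate, 6 should be the thermodynamic sink because its ring is unstrained and its C3=C4 bond is conjugated with the electron-rich arene, and the ortho-hydroxyl stays locked in its hydrogen bond to the acetyl oxygen and leaves the closure to the para-oxygen.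

**Step 4**
Reactants: 6 1-(5-hydroxy-7-methoxy-2,2-dimethyl-2H-chromen-6-yl)ethan-1-one; 7 benzoyl chloride
Product: 8 1-(5-hydroxy-7-methoxy-2,2-dimethyl-2H-chromen-6-yl)-3-phenylpropane-1,3-dione
Conditions: LiHMDS (3.3 equiv), THF, −78 to −10 °C; then PhCOCl (1.05 equiv), −78 °C to rt; aq. NH4Cl
Reagents that add atoms: benzoyl chloride (7), O=C(Cl)c1ccccc1
Why: Crossed Claisen condensation: the phenoxide–enolate dianion of the o-hydroxyacetophenone is C-benzoylated (any O-benzoate formed is carried on to the same diketone by Baker–Venkataraman acyl transfer under the excess base), the third equivalent of base stores the product as its enolate, and the buffered work-up avoids cyclodehydration to a flavone; no stereocentre is formed.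

**Compound list**
1 | 1-(2,4-dihydroxy-6-methoxyphenyl)ethan-1-one | CC(=O)c1c(O)cc(O)cc1OC | starting material
2 | 1-(2,4-dihydroxy-3-iodo-6-methoxyphenyl)ethan-1-one | CC(=O)c1c(O)c(I)c(O)cc1OC | intermediate
3 | isoprene (2-methylbuta-1,3-diene) | C=CC(C)=C | starting material
4 | rac-1-[4-hydroxy-6-methoxy-2-(prop-1-en-2-yl)-2,3-dihydro-1-benzofuran-5-yl]ethan-1-one | COc1cc2c(c(O)c1C(C)=O)CC(C(C)=C)O2 | intermediate
5 | 1-{2,4-dihydroxy-6-methoxy-3-[(1E)-3-methylbuta-1,3-dien-1-yl]phenyl}ethan-1-one (forms in the flask in step 3, not isolated) | CC(=O)c1c(OC)cc(O)c(/C=C/C(C)=C)c1O | intermediate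
6 | 1-(5-hydroxy-7-methoxy-2,2-dimethyl-2H-chromen-6-yl)ethan-1-one | COc1cc2c(c(O)c1C(C)=O)C=CC(C)(C)O2 | intermediate
7 | benzoyl chloride | O=C(Cl)c1ccccc1 | starting material
8 | 1-(5-hydroxy-7-methoxy-2,2-dimethyl-2H-chromen-6-yl)-3-phenylpropane-1,3-dione (achiral) | COc1cc2c(c(O)c1C(=O)CC(=O)c1ccccc1)C=CC(C)(C)O2 | target

**Totals**
Total step count: 4. Longest linear sequence: 4 steps (1 → 2 → 4 → 6 → 8).

**Steps most likely to fail**

First, step 3 (proposed new method). The palladium allyl/hydride manifold may stall at the ring-opened diene, or the double bond may migrate toward the aromatic 2-isopropylbenzofuran instead of the chain re-closing to the six-membered ring. The fallback uses known chemistry and opens and re-closes the ring stepwise. Setting out from 4, Markovnikov addition of HBr (HBr in AcOH, 0 °C) to the isopropenyl group should give the tertiary bromide rac-1-[2-(2-bromopropan-2-yl)-4-hydroxy-6-methoxy-2,3-dihydro-1-benzofuran-5-yl]ethan-1-one F1. Zinc dust with NH4Cl in aqueous THF should then open the dihydrofuran ring by reductive β-elimination (Boord-type) to the o-prenylphenol 1-[2,4-dihydroxy-6-methoxy-3-(3-methylbut-2-en-1-yl)phenyl]ethan-1-one F2. DDQ in benzene at 80 °C should cyclise F2 oxidatively (o-quinone methide, then oxa-6π electrocyclisation) through the non-chelated hydroxyl, and the route is rejoined at 6.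

Second, step 1. Iodination may also occur at C5 (between hydroxyl and methoxyl) or twice, so that the regiochemistry of the later ring is lost. The fallback delivers the carbon chain intramolecularly instead. Setting out from 1, Pd-catalysed addition of the free C4 hydroxyl to 2-methyl-2-vinyloxirane (Pd2(dba)3, racemic DACH-phenyl diphosphine ligand, CH2Cl2, rt) should give the tertiary allylic aryl ether rac-1-{2-hydroxy-4-[(1-hydroxy-2-methylbut-3-en-2-yl)oxy]-6-methoxyphenyl}ethan-1-one F3. Aromatic Claisen rearrangement (toluene, 110 °C), directed to C3 by the bond fixation of the chelated o-hydroxy ketone, should give 1-{2,4-dihydroxy-3-[(2E)-4-hydroxy-3-methylbut-2-en-1-yl]-6-methoxyphenyl}ethan-1-one F4. Dehydrative intramolecular allylic etherification (Pd(OAc)2, PPh3, Ti(OiPr)4, toluene, 50 °C; 5-exo attack of the C4 hydroxyl on the π-allyl unit) should close the dihydrofuran ring, and the route is rejoined at 4. This detour also bypasses step 2.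

Third, step 4. O-acylation or double acylation may compete with C-acylation, and the o-hydroxy-1,3-diketone may cyclodehydrate to a flavone during work-up. The fallback transfers the benzoyl group intramolecularly. Setting out from 6, O-benzoylation of the chelated hydroxyl (PhCOCl, pyridine, DMAP, rt) should give 6-acetyl-7-methoxy-2,2-dimethyl-2H-chromen-5-yl benzoate F5. Baker–Venkataraman rearrangement (KOH, pyridine, 50 °C; work-up with dilute AcOH) should then move the benzoyl group onto the ketone enolate, and the route is rejoined at 8.

**Further compounds**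
F1 | step 3 | rac-1-[2-(2-bromopropan-2-yl)-4-hydroxy-6-methoxy-2,3-dihydro-1-benzofuran-5-yl]ethan-1-one | COc1cc2c(c(O)c1C(C)=O)CC(C(C)(C)Br)O2
F2 | step 3 | 1-[2,4-dihydroxy-6-methoxy-3-(3-methylbut-2-en-1-yl)phenyl]ethan-1-one | CC(=O)c1c(OC)cc(O)c(CC=C(C)C)c1O
F3 | step 1 | rac-1-{2-hydroxy-4-[(1-hydroxy-2-methylbut-3-en-2-yl)oxy]-6-methoxyphenyl}ethan-1-one | CC(=O)c1c(O)cc(OC(C)(CO)C=C)cc1OC
F4 | step 1 | 1-{2,4-dihydroxy-3-[(2E)-4-hydroxy-3-methylbut-2-en-1-yl]-6-methoxyphenyl}ethan-1-one | CC(=O)c1c(O)c(C/C=C(\C)CO)c(O)cc1OC
F5 | step 4 | 6-acetyl-7-methoxy-2,2-dimethyl-2H-chromen-5-yl benzoate | COc1cc2c(c(OC(=O)c3ccccc3)c1C(C)=O)C=CC(C)(C)O2
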